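Rings are lettered A–G from the 2,4,6-trihydroxyphenoxy end. Ring A is not joined by O-arylation but grown on the ring B oxygen: its ether carbon C1, flanked by the hydroxylated carbons C2 and C6, maps onto the central carbon of a 2-aryloxymalonate, and C3–C4–C5 onto dimethyl 3-oxopentanedioate. One double Claisen benzannulation forges C2–C3 and C5–C6 and closes ring A as a phloroglucinol diester; its precursor is the malonate O-linked to a 4-benzyloxy-3,5-dimethoxyphenyl ring B unit. After decarboxylation and methylation, rings C–G are attached as C, D–E and F–G blocks by CuI-catalysed Ullmann couplings with Dakin unmasking, and BBr3 frees all eighteen phenols.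

Key step: step 4

Remark: the target has no stereocentre, so no step has to set or preserve configuration.

Step 1
Reactants: 1 syringaldehyde (4-hydroxy-3,5-dimethoxybenzaldehyde)
Product: 2 4-(benzyloxy)-3,5-dimethoxybenzaldehyde
Conditions: BnBr, K2CO3, DMF, 60 °C
Reagents that add atoms: benzyl bromide, BrCc1ccccc1
Why: Williamson O-benzylation of the acidic para-formyl phenol should be clean, and the benzyl ether survives methoxide, hydroxide and methylation yet is later removed without touching methyl ethers.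

Step 2
Reactants: 2 4-(benzyloxy)-3,5-dimethoxybenzaldehyde
Product: 4 4-(benzyloxy)-3,5-dimethoxyphenol, via aryl formate 3 (not isolated)
Conditions: mCPBA, CH2Cl2, 0 °C to rt; then K2CO3 (cat.), MeOH, rt
Reagents that add atoms: mCPBA (3-chloroperoxybenzoic acid), O=C(OO)c1cccc(Cl)c1
Why: Baeyer–Villiger oxidation of an electron-rich benzaldehyde proceeds with aryl migration (Dakin-type) to the formate, which mild methanolysis cleaves to the ring B phenol.

Step 3
Reactants: 4 4-(benzyloxy)-3,5-dimethoxyphenol; 5 dimethyl 2-chloromalonate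
Product: 6 dimethyl 2-[4-(benzyloxy)-3,5-dimethoxyphenoxy]malonate
Conditions: K2CO3, acetone, reflux
Reagents that add atoms: none
Why: Williamson SN2 O-alkylation of the unhindered phenoxide by the doubly ester-activated chloride is a standard entry to aryloxymalonates, and the chloride is preferred to the bromide because it should not transfer halogen to the electron-rich ring.

Step 4
Reactants: 6 dimethyl 2-[4-(benzyloxy)-3,5-dimethoxyphenoxy]malonate; 7 dimethyl 3-oxopentanedioate
Product: 9 dimethyl 5-[4-(benzyloxy)-3,5-dimethoxyphenoxy]-2,4,6-trihydroxybenzene-1,3-dicarboxylate, via open-chain diketo triester 8 (not isolated)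
Conditions: 7 (1.3 equiv), NaOMe (2.5 equiv), MeOH, 0 °C; add 6, reflux; MeOH distilled off, toluene, 110 °C; then aq HCl
Reagents that add atoms: none
Why: Proposed new method: the sodium enolate of 7 should C-acylate with one ester of 6 (intermolecular Claisen) to give 8, the second alpha carbon of 8 should then attack the remaining malonate ester, and the cyclohexane-1,3,5-trione so formed should enolise through its single C1–H to the aromatic phenoxide. The closest known reaction type is the alkoxide-mediated [3+3] condensation of a dialkyl malonate with a dialkyl 3-oxopentanedioate to a dialkyl 2,4,6-trihydroxyisophthalate, and the methoxide-mediated cyclocondensation of dimethyl aryloxymalonates with amidines shows that both esters of such a malonate are competent electrophiles; new here is a malonate whose central carbon carries an aryloxy group and only one hydrogen. Ring A closes in a 6-exo-trig Dieckmann-type acylation, and no stereocentre is created because C1 ends sp2. The step needs C- rather than O-acylation and cross- rather than self-condensation of 7: with matched methyl esters and methoxide, enol esters and pyranones are reopened and only the carbocycle drains irreversibly to the phenoxide, while 7 is kept as its enolate so that its ketone is not an electrophile. The one hydrogen on the malonate carbon of 6 is exactly what aromatisation requires, and the ring A C1–O bond is present from the start.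

Step 5
Reactants: 9 dimethyl 5-[4-(benzyloxy)-3,5-dimethoxyphenoxy]-2,4,6-trihydroxybenzene-1,3-dicarboxylate
Product: 11 2-[4-(benzyloxy)-3,5-dimethoxyphenoxy]benzene-1,3,5-triol, via dicarboxylic acid 10 (not isolated)
Conditions: KOH, H2O/MeOH, reflux, Ar; then aq HCl to pH 1, 60 °C
Reagents that add atoms: none
Why: Saponification followed by protodecarboxylation on acidification should be easy because each carboxyl group sits ortho and para to hydroxyls (a vinylogous beta-keto acid), as in the classical route to phloroglucinol, while the diaryl and benzyl ethers are inert.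

Step 6
Reactants: 11 2-[4-(benzyloxy)-3,5-dimethoxyphenoxy]benzene-1,3,5-triol
Product: 12 2-(benzyloxy)-1,3-dimethoxy-5-(2,4,6-trimethoxyphenoxy)benzene
Conditions: Me2SO4, K2CO3, acetone, reflux, Ar
Reagents that add atoms: dimethyl sulfate, COS(=O)(=O)OC
Why: Exhaustive Williamson O-methylation with the hard electrophile Me2SO4 in acetone favours O- over C-alkylation of the phloroglucinol ring and fixes ring A as its trimethyl ether.

Step 7
Reactants: 12 2-(benzyloxy)-1,3-dimethoxy-5-(2,4,6-trimethoxyphenoxy)benzene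
Product: 13 2,6-dimethoxy-4-(2,4,6-trimethoxyphenoxy)phenol
Conditions: H2 (1 atm), Pd/C, EtOAc/MeOH, rt
Reagents that add atoms: none
Why: Catalytic hydrogenolysis of the single benzyl ether should unveil only the ring B phenol, since methyl ethers and the diaryl ether are stable.

Step 8
Reactants: 14 5-iodo-1,2,3-trimethoxybenzene
Product: 15 6-iodo-2,3,4-trimethoxybenzaldehyde
Conditions: Cl2CHOMe, TiCl4, CH2Cl2, −10 to 0 °C; then H2O
Reagents that add atoms: dichloromethyl methyl ether, COC(Cl)Cl; water, O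
Why: Rieche formylation is an electrophilic aromatic substitution at one of the two equivalent free positions, each ortho and para to methoxy groups, so only one regioisomer can form and the formyl group lands ortho to iodine.

Step 9
Reactants: 13 2,6-dimethoxy-4-(2,4,6-trimethoxyphenoxy)phenol; 15 6-iodo-2,3,4-trimethoxybenzaldehyde
Product: 16 6-[2,6-dimethoxy-4-(2,4,6-trimethoxyphenoxy)phenoxy]-2,3,4-trimethoxybenzaldehyde
Conditions: CuI (10 mol %), picolinic acid (20 mol %), K3PO4, DMSO, 80 °C, Ar
Reagents that add atoms: none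
Why: Ullmann ether coupling in which the ortho-formyl group activates the C–I bond and the picolinate ligand system suits 2,6-disubstituted phenoxides; the aldehyde is the masked ring C hydroxyl.

Step 10
Reactants: 16 6-[2,6-dimethoxy-4-(2,4,6-trimethoxyphenoxy)phenoxy]-2,3,4-trimethoxybenzaldehyde
Product: 18 6-[2,6-dimethoxy-4-(2,4,6-trimethoxyphenoxy)phenoxy]-2,3,4-trimethoxyphenol, via aryl formate 17 (not isolated)
Conditions: mCPBA (1.1 equiv), CH2Cl2, 0 °C; then K2CO3 (cat.), MeOH, rt
Reagents that add atoms: mCPBA (3-chloroperoxybenzoic acid), O=C(OO)c1cccc(Cl)c1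
Why: Baeyer–Villiger (Dakin-type) oxidation in which the migrating carbon carries ortho-aryloxy, ortho-methoxy and para-methoxy donors, so aryl migration to the formate should be fast at 0 °C and outpace oxidation of the other rings.

Step 11
Reactants: 19 4-bromo-2,6-dimethoxyphenol; 15 6-iodo-2,3,4-trimethoxybenzaldehyde
Product: 20 6-(4-bromo-2,6-dimethoxyphenoxy)-2,3,4-trimethoxybenzaldehyde
Conditions: CuI (10 mol %), picolinic acid (20 mol %), K3PO4, DMSO, 60 °C, Ar
Reagents that add atoms: none
Why: Chemoselective Ullmann ether coupling, since the ortho-formyl C–I bond should react far faster than the C–Br bond para to the phenoxide oxygen, which stays as the handle for step 12.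

Step 12
Reactants: 18 6-[2,6-dimethoxy-4-(2,4,6-trimethoxyphenoxy)phenoxy]-2,3,4-trimethoxyphenol; 20 6-(4-bromo-2,6-dimethoxyphenoxy)-2,3,4-trimethoxybenzaldehyde
Product: 21 6-{2,6-dimethoxy-4-[2,3,4-trimethoxy-6-[2,6-dimethoxy-4-(2,4,6-trimethoxyphenoxy)phenoxy]phenoxy]phenoxy}-2,3,4-trimethoxybenzaldehyde (rings A–E, formyl group on ring E)
Conditions: CuI (20 mol %), picolinic acid (40 mol %), K3PO4, DMSO, 105 °C, Ar
Reagents that add atoms: none
Why: Ullmann ether coupling of a 2,6-dioxygenated phenoxide with an aryl bromide that has two free ortho positions, the favourable polarity for a doubly flanked diaryl ether oxygen; the non-enolisable aldehyde tolerates anhydrous K3PO4.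

Step 13
Reactants: 21 pentameric aldehyde (rings A–E)
Product: 23 6-{2,6-dimethoxy-4-[2,3,4-trimethoxy-6-[2,6-dimethoxy-4-(2,4,6-trimethoxyphenoxy)phenoxy]phenoxy]phenoxy}-2,3,4-trimethoxyphenol, via aryl formate 22 (not isolated)
Conditions: mCPBA (1.1 equiv), CH2Cl2, 0 °C; then K2CO3 (cat.), MeOH, rt
Reagents that add atoms: mCPBA (3-chloroperoxybenzoic acid), O=C(OO)c1cccc(Cl)c1
Why: Baeyer–Villiger (Dakin-type) oxidation as in step 10, unmasking the ring E hydroxyl next to the ring D ether.

Step 14
Reactants: 19 4-bromo-2,6-dimethoxyphenol; 24 (3,4,5-trimethoxyphenyl)boronic acid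
Product: 25 5-bromo-1,3-dimethoxy-2-(3,4,5-trimethoxyphenoxy)benzene
Conditions: Cu(OAc)2 (1.0 equiv), pyridine, 4 Å MS, CH2Cl2, air, rt
Reagents that add atoms: none
Why: Chan–Lam oxidative O-arylation at room temperature leaves the C–Br bond untouched, which a coupling of this bromophenol with an aryl halide could not guarantee.

Step 15
Reactants: 23 pentameric phenol (rings A–E); 25 5-bromo-1,3-dimethoxy-2-(3,4,5-trimethoxyphenoxy)benzene
Product: 26 octadeca-O-methyl ether of the target (rings A–G, every hydroxyl as OMe)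
Conditions: CuI (20 mol %), picolinic acid (40 mol %), K3PO4, DMSO, 105 °C, Ar
Reagents that add atoms: none
Why: Ullmann ether coupling of the same type as step 12 completes the heptameric skeleton with every hydroxyl as a methyl ether.

Step 16
Reactants: 26 octadeca-O-methyl ether of the target
Product: 27 target CNP0292517.0
Conditions: BBr3 (excess), CH2Cl2, −78 °C to rt; then H2O, Ar
Reagents that add atoms: none
Why: Lewis-acid ether cleavage with BBr3 breaks aryl methyl ethers at the methyl–oxygen bond and leaves diaryl ether bonds intact, so all eighteen phenols should be released in one operation.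

Compound list
1 | syringaldehyde (4-hydroxy-3,5-dimethoxybenzaldehyde) | COc1cc(C=O)cc(OC)c1O | starting material
2 | 4-(benzyloxy)-3,5-dimethoxybenzaldehyde | COc1cc(C=O)cc(OC)c1OCc1ccccc1 | intermediate
3 | 4-(benzyloxy)-3,5-dimethoxyphenyl formate (not isolated) | COc1cc(OC=O)cc(OC)c1OCc1ccccc1 | intermediate
4 | 4-(benzyloxy)-3,5-dimethoxyphenol | COc1cc(O)cc(OC)c1OCc1ccccc1 | intermediate
5 | dimethyl 2-chloromalonate | COC(=O)C(Cl)C(=O)OC | starting material
6 | dimethyl 2-[4-(benzyloxy)-3,5-dimethoxyphenoxy]malonate | COC(=O)C(Oc1cc(OC)c(OCc2ccccc2)c(OC)c1)C(=O)OC | intermediate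
7 | dimethyl 3-oxopentanedioate | COC(=O)CC(=O)CC(=O)OC | starting material
8 | trimethyl 1-[4-(benzyloxy)-3,5-dimethoxyphenoxy]-2,4-dioxopentane-1,3,5-tricarboxylate (not isolated; tautomer and epimer mixture) | COC(=O)CC(=O)C(C(=O)OC)C(=O)C(Oc1cc(OC)c(OCc2ccccc2)c(OC)c1)C(=O)OC | intermediate
9 | dimethyl 5-[4-(benzyloxy)-3,5-dimethoxyphenoxy]-2,4,6-trihydroxybenzene-1,3-dicarboxylate | COC(=O)c1c(O)c(C(=O)OC)c(O)c(Oc2cc(OC)c(OCc3ccccc3)c(OC)c2)c1O | intermediate
10 | 5-[4-(benzyloxy)-3,5-dimethoxyphenoxy]-2,4,6-trihydroxybenzene-1,3-dicarboxylic acid (not isolated) | OC(=O)c1c(O)c(C(=O)O)c(O)c(Oc2cc(OC)c(OCc3ccccc3)c(OC)c2)c1O | intermediate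
11 | 2-[4-(benzyloxy)-3,5-dimethoxyphenoxy]benzene-1,3,5-triol | Oc1cc(O)c(Oc2cc(OC)c(OCc3ccccc3)c(OC)c2)c(O)c1 | intermediate
12 | 2-(benzyloxy)-1,3-dimethoxy-5-(2,4,6-trimethoxyphenoxy)benzene | COc1cc(OC)c(Oc2cc(OC)c(OCc3ccccc3)c(OC)c2)c(OC)c1 | intermediate
13 | 2,6-dimethoxy-4-(2,4,6-trimethoxyphenoxy)phenol | COc1cc(OC)c(Oc2cc(OC)c(O)c(OC)c2)c(OC)c1 | intermediate
14 | 5-iodo-1,2,3-trimethoxybenzene | COc1cc(I)cc(OC)c1OC | starting material
15 | 6-iodo-2,3,4-trimethoxybenzaldehyde | COc1cc(I)c(C=O)c(OC)c1OC | intermediate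
16 | 6-[2,6-dimethoxy-4-(2,4,6-trimethoxyphenoxy)phenoxy]-2,3,4-trimethoxybenzaldehyde | COc1cc(OC)c(Oc2cc(OC)c(Oc3cc(OC)c(OC)c(OC)c3C=O)c(OC)c2)c(OC)c1 | intermediate
17 | 6-[2,6-dimethoxy-4-(2,4,6-trimethoxyphenoxy)phenoxy]-2,3,4-trimethoxyphenyl formate (not isolated) | COc1cc(OC)c(Oc2cc(OC)c(Oc3cc(OC)c(OC)c(OC)c3OC=O)c(OC)c2)c(OC)c1 | intermediate
18 | 6-[2,6-dimethoxy-4-(2,4,6-trimethoxyphenoxy)phenoxy]-2,3,4-trimethoxyphenol | COc1cc(OC)c(Oc2cc(OC)c(Oc3cc(OC)c(OC)c(OC)c3O)c(OC)c2)c(OC)c1 | intermediate
19 | 4-bromo-2,6-dimethoxyphenol | COc1cc(Br)cc(OC)c1O | starting material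
20 | 6-(4-bromo-2,6-dimethoxyphenoxy)-2,3,4-trimethoxybenzaldehyde | COc1cc(Br)cc(OC)c1Oc1cc(OC)c(OC)c(OC)c1C=O | intermediate
21 | 6-{2,6-dimethoxy-4-[2,3,4-trimethoxy-6-[2,6-dimethoxy-4-(2,4,6-trimethoxyphenoxy)phenoxy]phenoxy]phenoxy}-2,3,4-trimethoxybenzaldehyde | COc1cc(OC)c(Oc2cc(OC)c(Oc3cc(OC)c(OC)c(OC)c3Oc3cc(OC)c(Oc4cc(OC)c(OC)c(OC)c4C=O)c(OC)c3)c(OC)c2)c(OC)c1 | intermediate
22 | formate ester of phenol 23 (not isolated) | COc1cc(OC)c(Oc2cc(OC)c(Oc3cc(OC)c(OC)c(OC)c3Oc3cc(OC)c(Oc4cc(OC)c(OC)c(OC)c4OC=O)c(OC)c3)c(OC)c2)c(OC)c1 | intermediate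
23 | 6-{2,6-dimethoxy-4-[2,3,4-trimethoxy-6-[2,6-dimethoxy-4-(2,4,6-trimethoxyphenoxy)phenoxy]phenoxy]phenoxy}-2,3,4-trimethoxyphenol | COc1cc(OC)c(Oc2cc(OC)c(Oc3cc(OC)c(OC)c(OC)c3Oc3cc(OC)c(Oc4cc(OC)c(OC)c(OC)c4O)c(OC)c3)c(OC)c2)c(OC)c1 | intermediate
24 | (3,4,5-trimethoxyphenyl)boronic acid | COc1cc(B(O)O)cc(OC)c1OC | starting material
25 | 5-bromo-1,3-dimethoxy-2-(3,4,5-trimethoxyphenoxy)benzene | COc1cc(Br)cc(OC)c1Oc1cc(OC)c(OC)c(OC)c1 | intermediate
26 | octadeca-O-methyl ether of the target (rings A–G, all eighteen hydroxyls as OMe) | COc1cc(OC)c(Oc2cc(OC)c(Oc3cc(OC)c(OC)c(OC)c3Oc3cc(OC)c(Oc4cc(OC)c(OC)c(OC)c4Oc4cc(OC)c(Oc5cc(OC)c(OC)c(OC)c5)c(OC)c4)c(OC)c3)c(OC)c2)c(OC)c1 | intermediate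
27 | target CNP0292517.0: 2,4,6-trihydroxyphenyl (A)–O–2,6-dihydroxy-1,4-phenylene (B)–O–3,4,5-trihydroxy-1,2-phenylene (C)–O–D (as B)–O–E (as C)–O–F (as B)–O–3,4,5-trihydroxyphenyl (G) | Oc1cc(O)c(Oc2cc(O)c(Oc3cc(O)c(O)c(O)c3Oc3cc(O)c(Oc4cc(O)c(O)c(O)c4Oc4cc(O)c(Oc5cc(O)c(O)c(O)c5)c(O)c4)c(O)c3)c(O)c2)c(O)c1 | target

Total step count: 16.
Longest linear sequence: 13 steps (steps 1–7, 9, 10, 12, 13, 15 and 16).

Steps most likely to fail

1. Step 4 (Proposed new method). Possible failure modes are self-condensation of 7, O-acylation leading to a pyranone that does not revert, retro-Claisen acyl scrambling of 8, and loss of electrophilicity because 6 is itself deprotonated. The fallback uses known chemistry and makes the ring A–O–ring B bond by arylation instead of ring construction. It sets out from 19: O-benzylation (BnBr, K2CO3, DMF) should give 2-(benzyloxy)-5-bromo-1,3-dimethoxybenzene F1. An Ullmann ether coupling of F1 with commercial 2,4,6-trimethoxyphenol (CuI, picolinic acid, K3PO4, DMSO, 105 °C) should then give 12, where it rejoins the route before step 7.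

2. Step 12. The coupling of a doubly flanked phenoxide with an electron-rich aryl bromide may stall, with hydrodebromination of 20 or oxidation of the phenoxide taking over. The fallback replaces the halide coupling by an oxidative boron coupling. It sets out from 20: Miyaura borylation (B2pin2, PdCl2(dppf), KOAc, dioxane, 80 °C) should give 2,3,4-trimethoxy-6-[2,6-dimethoxy-4-(4,4,5,5-tetramethyl-1,3,2-dioxaborolan-2-yl)phenoxy]benzaldehyde F2. A Chan–Lam O-arylation of 18 with F2 (Cu(OAc)2, pyridine, B(OH)3, 4 Å MS, MeCN, air, 60 °C) should then give 21, where it rejoins the route before step 13.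

3. Step 16. Ether cleavage may stop short and leave partly methylated mixtures, and the pyrogallol-type rings may oxidise in air during isolation of the free polyphenol. The fallback changes both the cleavage mode and the isolation. It sets out from 26: the hard acid–soft nucleophile pair AlCl3/EtSH (CH2Cl2, 0 °C to rt) should remove the methyl groups, and the crude product is acetylated without isolation (Ac2O, pyridine) to the octadecaacetate of the target F3, which is stable and can be purified on silica. Acid-catalysed methanolysis (HCl in MeOH, rt, Ar) should then return 27 without exposure to base.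

Further compounds
F1 | step 4 | 2-(benzyloxy)-5-bromo-1,3-dimethoxybenzene | COc1cc(Br)cc(OC)c1OCc1ccccc1
F2 | step 12 | 2,3,4-trimethoxy-6-[2,6-dimethoxy-4-(4,4,5,5-tetramethyl-1,3,2-dioxaborolan-2-yl)phenoxy]benzaldehyde | COc1cc(B2OC(C)(C)C(C)(C)O2)cc(OC)c1Oc1cc(OC)c(OC)c(OC)c1C=O
F3 | step 16 | octadecaacetate of the target (all eighteen hydroxyls as OAc) | CC(=O)Oc1cc(OC(C)=O)c(Oc2cc(OC(C)=O)c(Oc3cc(OC(C)=O)c(OC(C)=O)c(OC(C)=O)c3Oc3cc(OC(C)=O)c(Oc4cc(OC(C)=O)c(OC(C)=O)c(OC(C)=O)c4Oc4cc(OC(C)=O)c(Oc5cc(OC(C)=O)c(OC(C)=O)c(OC(C)=O)c5)c(OC(C)=O)c4)c(OC(C)=O)c3)c(OC(C)=O)c2)c(OC(C)=O)c1
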